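**Plan**
- Retrosynthesis: the methylene bridge is cut at C7–CH2 and at CH2–C3 of the pyranone (phenol 15, pyranone 19, one CH2 unit). The exocyclic C=CH2 goes back to a ketone. Ring B is cut at C3a–C3 and C7a–O1. The pyranone is cut at its lactone C–O bond and at the acyl–carbon bond of a 3,5-dioxo ester.
- Enabling feature: C3a–C3 and C7a–O1 sit on adjacent carbons of ring A and the C3–C2–O1 unit is a masked terminal oxirane. Ring B can therefore be made from an aryl iodide (iodine on C7a) and an enantiopure epoxide by palladium/norbornene catalysis.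
- Forward: ring A is bought as 2',6'-dihydroxyacetophenone, MOM-protected and iodinated para to the acetyl group (4). Epoxide 10 is made in three steps. Step 6 closes ring B. The carbinol next to C2 is then converted into the 1,1-disubstituted alkene and the MOM groups are removed. Ring C (pyranone 19, two steps) is attached through a CH2 unit at C7 in the last step.
- Stereochemistry: the only stereocentre, C2 (R), is the oxirane carbon of 10. It is set by the L-(+)-tartrate-controlled kinetic-resolution epoxidation and carried through step 6 with retention, because its C–O bond is never broken. The neighbouring silyloxy carbon is sacrificial and is erased at the ketone stage.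

Key step: step 6

Remark: ring A is the benzene ring, ring B the dihydrofuran ring, ring C the pyranone; atoms of rings A and B carry the 2,3-dihydro-1-benzofuran numbers (O1, C2, C3, C3a, C4–C7, C7a). The bridgehead-substituted norbornene of step 6 is a known cocatalyst and is taken as available.

**Step 1**
Reactants: 1 1-(2,6-dihydroxyphenyl)ethanone
Product: 2 1-[2,6-bis(methoxymethoxy)phenyl]ethanone
Conditions: NaH, MOMCl, DMF, 0 °C to rt
Reagents that add atoms: chloromethyl methyl ether (MOMCl), COCCl
Why: Williamson-type etherification of both phenoxides (the hydrogen-bonded ortho-hydroxy ketone needs full deprotonation by NaH) gives the bis-acetal, a standard protection of 2,6-dihydroxyacetophenones.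

**Step 2**
Reactants: 2 1-[2,6-bis(methoxymethoxy)phenyl]ethanone
Product: 4 1-[4-iodo-2,6-bis(methoxymethoxy)phenyl]ethanone, via aryl pinacol boronate 3 (not isolated)
Conditions: [Ir(OMe)(cod)]2 (cat.), 4,4'-di-tert-butyl-2,2'-bipyridine, B2pin2, THF, 80 °C; evaporate; then CuI (cat.), 1,10-phenanthroline, KI, MeOH/H2O, air, 80 °C
Reagents that add atoms: potassium iodide, [K+].[I-]
Why: Iridium-catalysed aromatic C–H borylation is sterically governed and takes place only at the C–H without an ortho neighbour (para to the acetyl group), and copper-mediated iododeboronation under air then exchanges boron for iodine at that carbon.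

**Step 3**
Reactants: 5 5-bromo-2-methylpent-2-ene; 6 acrolein (prop-2-enal)
Product: 8 (±)-7-methylocta-1,6-dien-3-ol, via homoprenylmagnesium bromide 7 (not isolated)
Conditions: Mg, THF, rt to 40 °C; then 6, THF, −78 to 0 °C; aq NH4Cl
Reagents that add atoms: none
Why: Grignard formation and 1,2-addition to the enal at low temperature give the racemic secondary allylic alcohol.

**Step 4**
Reactants: 8 (±)-7-methylocta-1,6-dien-3-ol
Product: 9 (1S)-5-methyl-1-[(2R)-oxiran-2-yl]hex-4-en-1-ol
Conditions: Ti(OiPr)4 (10 mol %), L-(+)-diisopropyl tartrate (15 mol %), t-BuOOH (0.45 equiv), 4 Å molecular sieves, CH2Cl2, −20 °C; chromatography removes unreacted (R)-8 and the minor threo isomer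
Reagents that add atoms: tert-butyl hydroperoxide, CC(C)(C)OO
Why: Sharpless kinetic resolution: with L-(+)-tartrate the (S)-alcohol is the fast-reacting enantiomer and is epoxidised on the alkene face that makes the oxirane carbon R (erythro product, reagent control matched with the carbinol centre), the slow (R)-alcohol is left behind, and the remote trisubstituted alkene, which is not allylic to the titanium-bound hydroxyl, is not touched.

**Step 5**
Reactants: 9 (1S)-5-methyl-1-[(2R)-oxiran-2-yl]hex-4-en-1-ol
Product: 10 tert-butyldimethyl{[(1S)-5-methyl-1-[(2R)-oxiran-2-yl]hex-4-en-1-yl]oxy}silane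
Conditions: TBSCl, imidazole, DMF, rt
Reagents that add atoms: tert-butyldimethylsilyl chloride, CC(C)(C)[Si](C)(C)Cl
Why: Imidazole-promoted silylation of the secondary alcohol is routine and removes the free hydroxyl that could undergo Payne rearrangement or bind palladium in step 6.

**Step 6**
Reactants: 4 1-[4-iodo-2,6-bis(methoxymethoxy)phenyl]ethanone; 10 tert-butyldimethyl{[(1S)-5-methyl-1-[(2R)-oxiran-2-yl]hex-4-en-1-yl]oxy}silane
Product: 11 1-[(2R)-2-[(1S)-1-{[tert-butyl(dimethyl)silyl]oxy}-5-methylhex-4-en-1-yl]-4,6-bis(methoxymethoxy)-2,3-dihydro-1-benzofuran-5-yl]ethanone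
Conditions: Pd(OAc)2 (10 mol %), RuPhos (20 mol %), 1-butylbicyclo[2.2.1]hept-2-ene (bridgehead-substituted norbornene, 0.5 equiv), Cs2CO3, 1,4-dioxane, 100 °C; 4 in excess (1.5 equiv)
Reagents that add atoms: none
Why: Zerovalent palladium formed from Pd(OAc)2 and the phosphine inserts into the C7a–I bond of 4, the norbornene inserts into the aryl–palladium bond and carbonate-assisted palladation of the neighbouring C3a–H gives an aryl–norbornyl palladacycle of divalent palladium; this opens oxirane 10 at its CH2 terminus in an SN2-type oxidative addition (tetravalent palladium), reductive elimination makes C3a–C3, the norbornene is expelled by β-carbon elimination and the pendant alkoxide is coupled to C7a. The closest known reaction type is the palladium/norbornene (Catellani-type) annulation of aryl iodides with terminal epoxides to 2,3-dihydrobenzofurans, run here with a bridgehead-substituted norbornene of the kind used for aryl iodides that lack an ortho substituent. Ring B closes by intramolecular C(aryl)–O reductive elimination from a six-membered aryl palladium alkoxide, a 5-exo closure onto the ipso carbon. No stereocentre is formed: the C2–O bond of the oxirane is never broken, so C2 of 11 keeps the R configuration of 10. The step needs opening only at the oxirane CH2, which a terminal epoxide with a bulky silyloxy neighbour secures, and one ortho-alkylation only, for which the bridgehead substituent (fast norbornene extrusion after a single alkylation), the MOM ethers flanking both ortho positions and the use of 10 as the limiting partner are relied on; 4 is symmetrical, so either ortho C–H gives 11 and the other one remains as C7–H for step 13.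

**Step 7**
Reactants: 11 1-[(2R)-2-[(1S)-1-{[tert-butyl(dimethyl)silyl]oxy}-5-methylhex-4-en-1-yl]-4,6-bis(methoxymethoxy)-2,3-dihydro-1-benzofuran-5-yl]ethanone
Product: 12 1-[(2R)-2-[(1S)-1-hydroxy-5-methylhex-4-en-1-yl]-4,6-bis(methoxymethoxy)-2,3-dihydro-1-benzofuran-5-yl]ethanone
Conditions: Bu4NF, THF, 0 °C to rt
Reagents that add atoms: none
Why: Fluoride-mediated cleavage of the Si–O bond frees the secondary alcohol while the MOM ethers, the aryl ketone and the alkene are inert.

**Step 8**
Reactants: 12 1-[(2R)-2-[(1S)-1-hydroxy-5-methylhex-4-en-1-yl]-4,6-bis(methoxymethoxy)-2,3-dihydro-1-benzofuran-5-yl]ethanone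
Product: 13 1-[(2R)-5-acetyl-4,6-bis(methoxymethoxy)-2,3-dihydro-1-benzofuran-2-yl]-5-methylhex-4-en-1-one
Conditions: Dess–Martin periodinane, NaHCO3, CH2Cl2, 0 °C to rt
Reagents that add atoms: none
Why: Dess–Martin oxidation under bicarbonate buffering converts the alcohol into the ketone under non-enolising conditions, so the α-aryloxy stereocentre C2 should survive.

**Step 9**
Reactants: 13 1-[(2R)-5-acetyl-4,6-bis(methoxymethoxy)-2,3-dihydro-1-benzofuran-2-yl]-5-methylhex-4-en-1-one
Product: 14 1-[(2R)-4,6-bis(methoxymethoxy)-2-(6-methylhepta-1,5-dien-2-yl)-2,3-dihydro-1-benzofuran-5-yl]ethanone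
Conditions: Cp2TiMe2 (about 2 equiv), toluene/THF, 65 °C, dark
Reagents that add atoms: dimethyltitanocene (Cp2TiMe2), C[Ti](C)(C1C=CC=C1)C1C=CC=C1
Why: Petasis methylenation proceeds through a titanium methylidene and an oxatitanacyclobutane under neutral conditions, so C2 next to the carbonyl is not epimerised, and the open side-chain ketone should react well before the acetyl group that is twisted and shielded by two ortho MOM ethers.

**Step 10**
Reactants: 14 1-[(2R)-4,6-bis(methoxymethoxy)-2-(6-methylhepta-1,5-dien-2-yl)-2,3-dihydro-1-benzofuran-5-yl]ethanone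
Product: 15 1-[(2R)-4,6-dihydroxy-2-(6-methylhepta-1,5-dien-2-yl)-2,3-dihydro-1-benzofuran-5-yl]ethanone
Conditions: HCl (3 M aq, cat.), MeOH, rt
Reagents that add atoms: none
Why: Acid-catalysed methanolysis of the acetals is fast for aryl MOM ethers ortho to a carbonyl group, so dilute acid at room temperature suffices and should leave the allylic aryl ether C2–O1 and both alkenes intact.

**Step 11**
Reactants: 16 methyl 3-oxopentanoate
Product: 18 methyl 4-methyl-3,5-dioxoheptanoate, via dilithium dienolate 17 (not isolated)
Conditions: LiN(iPr)2 (2.2 equiv), THF, −78 to 0 °C; then EtC(O)N(OMe)Me, −78 to 0 °C; 1 M HCl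
Reagents that add atoms: N-methoxy-N-methylpropanamide, CCC(=O)N(C)OC
Why: In the dianion of the β-keto ester the γ-carbon is the more nucleophilic site and is C-acylated once by the Weinreb amide, whose stable chelated adduct prevents over-addition (Claisen-type acylation of a Weiler dianion).

**Step 12**
Reactants: 18 methyl 4-methyl-3,5-dioxoheptanoate
Product: 19 6-ethyl-4-hydroxy-5-methyl-2H-pyran-2-one
Conditions: DBU, toluene, 110 °C; then 1 M HCl
Reagents that add atoms: none
Why: Base-induced lactonisation of the 3,5-dioxo ester through its 5-enolate onto the ester carbonyl (6-exo-trig acyl substitution) is the standard route to 4-hydroxy-2-pyranones.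

**Step 13**
Reactants: 19 6-ethyl-4-hydroxy-5-methyl-2H-pyran-2-one; 15 1-[(2R)-4,6-dihydroxy-2-(6-methylhepta-1,5-dien-2-yl)-2,3-dihydro-1-benzofuran-5-yl]ethanone
Product: 22 3-{[(2R)-5-acetyl-4,6-dihydroxy-2-(6-methylhepta-1,5-dien-2-yl)-2,3-dihydro-1-benzofuran-7-yl]methyl}-6-ethyl-4-hydroxy-5-methyl-2H-pyran-2-one, via pyranone Mannich base 20 (not isolated), via pyranone methide 21 (not isolated)
Conditions: 19, Me2N=CH2+ I−, MeCN, rt; then 15, 40–60 °C
Reagents that add atoms: dimethyl(methylidene)ammonium iodide, C=[N+](C)C.[I-]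
Why: Mannich reaction at C3 of the pyranone followed by loss of dimethylamine gives a pyranone methide, which is captured by C7, the only free and most electron-rich carbon of ring A, in a Friedel–Crafts-type conjugate addition as used for methylene-bridged acylphloroglucinol–pyranone dimers; C2 is remote and unaffected.

**Compound list**
1 | 1-(2,6-dihydroxyphenyl)ethanone | CC(=O)c1c(O)cccc1O | starting material
2 | 1-[2,6-bis(methoxymethoxy)phenyl]ethanone | CC(=O)c1c(OCOC)cccc1OCOC | intermediate
3 | 1-[2,6-bis(methoxymethoxy)-4-(4,4,5,5-tetramethyl-1,3,2-dioxaborolan-2-yl)phenyl]ethanone | CC(=O)c1c(OCOC)cc(B2OC(C)(C)C(C)(C)O2)cc1OCOC | intermediate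
4 | 1-[4-iodo-2,6-bis(methoxymethoxy)phenyl]ethanone | CC(=O)c1c(OCOC)cc(I)cc1OCOC | intermediate
5 | 5-bromo-2-methylpent-2-ene | CC(C)=CCCBr | starting material
6 | acrolein (prop-2-enal) | C=CC=O | starting material
7 | (4-methylpent-3-en-1-yl)magnesium bromide | CC(C)=CCC[Mg]Br | intermediate
8 | (±)-7-methylocta-1,6-dien-3-ol | CC(C)=CCCC(O)C=C | intermediate
9 | (1S)-5-methyl-1-[(2R)-oxiran-2-yl]hex-4-en-1-ol | CC(C)=CCC[C@H](O)[C@H]1CO1 | intermediate
10 | tert-butyldimethyl{[(1S)-5-methyl-1-[(2R)-oxiran-2-yl]hex-4-en-1-yl]oxy}silane | CC(C)=CCC[C@H](O[Si](C)(C)C(C)(C)C)[C@H]1CO1 | intermediate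
11 | 1-[(2R)-2-[(1S)-1-{[tert-butyl(dimethyl)silyl]oxy}-5-methylhex-4-en-1-yl]-4,6-bis(methoxymethoxy)-2,3-dihydro-1-benzofuran-5-yl]ethanone | CC(C)=CCC[C@H](O[Si](C)(C)C(C)(C)C)[C@H]1Cc2c(OCOC)c(C(C)=O)c(OCOC)cc2O1 | intermediate
12 | 1-[(2R)-2-[(1S)-1-hydroxy-5-methylhex-4-en-1-yl]-4,6-bis(methoxymethoxy)-2,3-dihydro-1-benzofuran-5-yl]ethanone | CC(C)=CCC[C@H](O)[C@H]1Cc2c(OCOC)c(C(C)=O)c(OCOC)cc2O1 | intermediate
13 | 1-[(2R)-5-acetyl-4,6-bis(methoxymethoxy)-2,3-dihydro-1-benzofuran-2-yl]-5-methylhex-4-en-1-one | CC(C)=CCCC(=O)[C@H]1Cc2c(OCOC)c(C(C)=O)c(OCOC)cc2O1 | intermediate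
14 | 1-[(2R)-4,6-bis(methoxymethoxy)-2-(6-methylhepta-1,5-dien-2-yl)-2,3-dihydro-1-benzofuran-5-yl]ethanone | C=C(CCC=C(C)C)[C@H]1Cc2c(OCOC)c(C(C)=O)c(OCOC)cc2O1 | intermediate
15 | 1-[(2R)-4,6-dihydroxy-2-(6-methylhepta-1,5-dien-2-yl)-2,3-dihydro-1-benzofuran-5-yl]ethanone | C=C(CCC=C(C)C)[C@H]1Cc2c(O)c(C(C)=O)c(O)cc2O1 | intermediate
16 | methyl 3-oxopentanoate | CCC(=O)CC(=O)OC | starting material
17 | dilithium dienolate of methyl 3-oxopentanoate | CC=C([O-])C=C([O-])OC.[Li+].[Li+] | intermediate
18 | methyl 4-methyl-3,5-dioxoheptanoate (racemic, enolisable) | CCC(=O)C(C)C(=O)CC(=O)OC | intermediate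
19 | 6-ethyl-4-hydroxy-5-methyl-2H-pyran-2-one | CCc1oc(=O)cc(O)c1C | intermediate
20 | 3-[(dimethylamino)methyl]-6-ethyl-4-hydroxy-5-methyl-2H-pyran-2-one | CCc1oc(=O)c(CN(C)C)c(O)c1C | intermediate
21 | 6-ethyl-5-methyl-3-methylidene-2H-pyran-2,4(3H)-dione | CCC1=C(C)C(=O)C(=C)C(=O)O1 | intermediate
22 | 3-{[(2R)-5-acetyl-4,6-dihydroxy-2-(6-methylhepta-1,5-dien-2-yl)-2,3-dihydro-1-benzofuran-7-yl]methyl}-6-ethyl-4-hydroxy-5-methyl-2H-pyran-2-one | C=C(CCC=C(C)C)[C@H]1Cc2c(O)c(C(C)=O)c(O)c(Cc3c(O)c(C)c(CC)oc3=O)c2O1 | target

**Count and risks**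
Total: 13 steps. Longest linear sequence: 9 steps (3, 4, 5, 6, 7, 8, 9, 10, 13).

1. Step 6. What may go wrong: a second ortho-alkylation before the norbornene leaves, slow palladation of a C–H that lies next to a MOM ether, or β-hydride loss from the palladium alkoxide in place of C–O bond formation. Fallback, setting out from 4 and returning at 14: palladium-catalysed hydroxylation of 4 (Pd2(dba)3, tBuXPhos, KOH, dioxane/H2O, 100 °C) would give 1-[4-hydroxy-2,6-bis(methoxymethoxy)phenyl]ethanone F1. Iodination next to the new phenol (N-iodosuccinimide, MeCN, 0 °C; the two ortho sites are equivalent) would give 1-[4-hydroxy-3-iodo-2,6-bis(methoxymethoxy)phenyl]ethanone F2. A Larock-type heteroannulation of F2 with commercial myrcene (7-methyl-3-methylideneocta-1,6-diene; Pd(OAc)2, a chiral phosphine, K2CO3, 80–100 °C) would then give 14 directly: the aryl group adds to the unsubstituted vinyl terminus and the phenoxide attacks the internal carbon of the π-allyl palladium, forming C3a–C3 and C2–O1. Ring B would then close at C2–O1 instead of C7a–O1, C2 would be set by the chiral ligand (enantioselective variants of this annulation of 2-halophenols with 1,3-dienes are documented), and steps 6 to 9 would be bypassed.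

2. Step 9. What may go wrong: loss of chemoselectivity, with the acetyl group also being methylenated once the side-chain ketone is consumed, or erosion of C2 by enolisation during the heated reaction. Fallback, setting out from 13 and returning at 14: chelation-assisted addition of Me3SiCH2MgCl (with CeCl3, THF, −78 °C) to the α-aryloxy ketone, which is far more accessible than the hindered aryl ketone, would give 1-[(2R)-2-[2-hydroxy-6-methyl-1-(trimethylsilyl)hept-5-en-2-yl]-4,6-bis(methoxymethoxy)-2,3-dihydro-1-benzofuran-5-yl]ethanone F3 (mixture at the new carbinol carbon). Peterson elimination (KH, THF, 0 °C to rt) would then give 14, replacing carbonyl–methylidene metathesis by addition and elimination.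

3. Step 13. What may go wrong: self-coupling of the pyranone methide with a second pyranone outrunning the cross-coupling at C7. Fallback, setting out from 15 and returning at 22, with the roles of the partners reversed: aminomethylation of 15 at C7 (Me2N=CH2+ I−, CH2Cl2, rt, no pyranone present) would give 1-[(2R)-7-[(dimethylamino)methyl]-4,6-dihydroxy-2-(6-methylhepta-1,5-dien-2-yl)-2,3-dihydro-1-benzofuran-5-yl]ethanone F4. On heating with 19 (dioxane, 90 °C) F4 would lose dimethylamine to the ortho-quinone methide (2R)-5-acetyl-4-hydroxy-7-methylidene-2-(6-methylhepta-1,5-dien-2-yl)-2,3-dihydro-1-benzofuran-6(7H)-one F5, which would be trapped at C3 of the pyranone by Michael addition to give 22.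

**Further compounds**
F1 | step 6 | 1-[4-hydroxy-2,6-bis(methoxymethoxy)phenyl]ethanone | CC(=O)c1c(OCOC)cc(O)cc1OCOC
F2 | step 6 | 1-[4-hydroxy-3-iodo-2,6-bis(methoxymethoxy)phenyl]ethanone | CC(=O)c1c(OCOC)cc(O)c(I)c1OCOC
F3 | step 9 | 1-[(2R)-2-[2-hydroxy-6-methyl-1-(trimethylsilyl)hept-5-en-2-yl]-4,6-bis(methoxymethoxy)-2,3-dihydro-1-benzofuran-5-yl]ethanone | CC(C)=CCCC(O)(C[Si](C)(C)C)[C@H]1Cc2c(OCOC)c(C(C)=O)c(OCOC)cc2O1
F4 | step 13 | 1-[(2R)-7-[(dimethylamino)methyl]-4,6-dihydroxy-2-(6-methylhepta-1,5-dien-2-yl)-2,3-dihydro-1-benzofuran-5-yl]ethanone | C=C(CCC=C(C)C)[C@H]1Cc2c(O)c(C(C)=O)c(O)c(CN(C)C)c2O1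
F5 | step 13 | (2R)-5-acetyl-4-hydroxy-7-methylidene-2-(6-methylhepta-1,5-dien-2-yl)-2,3-dihydro-1-benzofuran-6(7H)-one | C=C(CCC=C(C)C)[C@H]1CC2=C(O1)C(=C)C(=O)C(C(C)=O)=C2O
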